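If target keeps climbing after the starting material has gone, count half-lives of whatever lies between them before trusting a plateau.

all flasks: free catalyst 15 mol%
- Tuesday's: starting material 0.12 M; impurity 5.8 mM; temperature 0 °C; run made earlier
- Sunday's: starting material 0.50 M; impurity 5.8 mM; temperature 15 °C; run made earlier
- Thursday's: starting material 0.25 M; impurity 8.7 mM; temperature 0 °C; run made earlier
- epsilon: starting material 0.25 M; impurity 5.8 mM; temperature 25 °C; time 5.0 min
- delta: starting material 0.25 M; impurity 5.8 mM; temperature 5 °C; time 5.0 min

- Tuesday's (time / min: target / %, starting material / %): 0.500: 0.6, 42.0; 0.833: 2.2, 23.2; 1.33: 4.6, 10.2; 2.00: 8.7, 2.1; 4.00: 18.1, 0; 6.00: 27.1, 0.1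
- Sunday's (time / min: target / %, starting material / %): 0.333: 19.4, 2.8; 0.500: 28.7, 0; 0.833: 43.7, 0.1; 1.33: 56.9, 1.1; 2.50: 66.9, 0.5; 4.00: 69.9, 0
- Thursday's (time / min: target / %, starting material / %): 1.33: 11.1, 10.5; 2.50: 23.3, 1.8; 4.00: 36.9, 0.1; 5.00: 43.6, 0.6; 6.00: 49.6, 0.5

(each reading ± 0.5 percentage points)



- which of the two there is more of at the end, epsilon (uncatalysed product / target)
- which of the two there is more of at the end, delta (uncatalysed product / target)
- final target, as a percentage of the starting material charged, in epsilon
- final target, as a percentage of the starting material charged, in delta

Read the lag first. In Tuesday's run the starting material is down to 2.1 % after 2.00 min, while target stands at 8.7 % and goes on to 27.1 % after 6.00 min, so I take an intermediate to lie between them. Take Sunday's last reading, 69.9 % of target, as the plateau, and assume as my own step that it holds at other temperatures; Thursday's run is still climbing at 49.6 % and shows none of its own.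

Assume next that impurity takes free catalyst one for one, and subtract it from the catalyst charged. The working catalyst then stays constant, so the intermediate falls pseudo-first-order. The approach to the plateau gives a constant per working catalyst of 20.1 /M/min in Sunday's run and 8.24 /M/min in Thursday's run, both readings.

Carry that constant along the temperature scale as a fixed ratio per degree. Epsilon gets 36.4 /M/min and delta 11.1 /M/min. Dividing ln(2) by the constant times the difference of c(free catalyst) and c(impurity) gives the intermediate half-lives of 0.601 min in epsilon and 1.97 min in delta. In 5.0 min epsilon therefore gets 8.31 of them and delta 2.54. Call this number, the time allowed over the intermediate's half-life, the half-life count.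

The bench rule calls a first-order change finished after 5 half-lives. Epsilon passes that, so I put it on the plateau at 69.7 %. Delta falls short, so the rule stops there, and the unfinished fraction leaves 57.9 %. I expect target to lead in both flasks.

The forecast differs on epsilon, naming uncatalysed product with 32 % of target. For delta it names target with 55 %. Its ground: “The leak has the higher activation energy”.

Epsilon ends with 67.8 % of target and 31.9 % of uncatalysed product, delta with 56.2 % and 25.9 %.

    starting material → intermediate (k = 0.0400 /s, Ea = 76.0 kJ/mol)
    free catalyst + intermediate → free catalyst + target (k = 0.160 /M/s, Ea = 44.0 kJ/mol)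
    free catalyst + impurity → spent catalyst (k = 170 /M/s, Ea = 46.0 kJ/mol)
    starting material → uncatalysed product (k = 0.0140 /s, Ea = 86.0 kJ/mol)
    (constants at 5 °C)

At epsilon's start, starting material went to intermediate 2.1 times as fast as to uncatalysed product. In epsilon, uncatalysed product stands at 31.9 % after 2.50 min and at 31.9 % after 5.00 min. Beside a count of 8.31, epsilon holds 0.302 % of intermediate at the end; beside 2.54, delta holds 17.9 %. Now take epsilon with 3.8 mol% of free catalyst: working catalyst drops to 3.70 mM, the count to 0.970, and the target reckoned on epsilon's 68.1 % at 50.0 min to 33.3 %. That flask gives 31.9 % of target with 36.2 % of intermediate.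

The numbers in the tables are simulated on assumed constants.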